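**Assumption:** the target is built exactly as written in the SMILES. Each ester alcohol is therefore the (4R,4aR,6R,7R,7aS)-amino alcohol, and the cyclobutane is (1R,2S,3S,4S) with C1 = C(CH3)(CO2R), C2 = CH(side chain), C3 = CH(CO2R), C4 = CH(aryl).

## Retrosynthetic overview

- The cyclobutane is cut last into two (E)-alkenes: the feruloyl ester of the amino alcohol and the bis(amino alcohol) ester of (2E,6E)-2,6-dimethylocta-2,6-dienedioic acid, joined head-to-tail by a sensitised crossed [2+2] photocycloaddition.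
- Both esters come from one amino alcohol; the cinnamate is built on its oxygen (malonate half-ester, then Knoevenagel–Doebner with vanillin), and the diacid comes from geraniol.
- The amino alcohol comes from a carbamate-tethered 1,7-enyne by an intramolecular Pauson–Khand reaction that forms the piperidine and cyclopentenone rings together, then hydrogenation, C7 epimerisation and hydride reduction.
- The only purchased stereocentre is that of (2R)-3-bromo-2-methylpropan-1-ol; it becomes C4 and relays to C4a, C7a, C7 and C6.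
- Ring order: piperidine and cyclopentane (one step, three times used), then the cyclobutane.

## Route

**Step 1**
Reactants: 1 (2R)-3-bromo-2-methylpropan-1-ol; 2 but-2-yn-1-amine hydrochloride
Product: 3 (2S)-3-(but-2-yn-1-ylamino)-2-methylpropan-1-ol
Conditions: 2 (3 equiv), K2CO3 (5 equiv), NaI (10 mol%), MeCN, 70 °C, sealed vessel, 24 h
Reagents that add atoms: none
Why: Iodide-assisted SN2 amine alkylation at the primary CH2Br; the purchased stereocentre is untouched (R becomes S only because CH2OH now outranks CH2N).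

**Step 2**
Reactants: 3 (2S)-3-(but-2-yn-1-ylamino)-2-methylpropan-1-ol
Product: 4 methyl but-2-yn-1-yl[(2S)-3-hydroxy-2-methylpropyl]carbamate
Conditions: ClCO2Me (1.05 equiv), NaHCO3, CH2Cl2/H2O, 0 °C
Reagents that add atoms: methyl chloroformate, COC(=O)Cl
Why: Schotten–Baumann N-acylation; the secondary amine outcompetes the primary alcohol, and the carbamate both masks the basic nitrogen for the cobalt step and is the latent N-methyl group.

**Step 3**
Reactants: 4 methyl but-2-yn-1-yl[(2S)-3-hydroxy-2-methylpropyl]carbamate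
Product: 6 methyl but-2-yn-1-yl[(2R)-2-methylbut-3-en-1-yl]carbamate, via aldehyde 5 (not isolated)
Conditions: (COCl)2, DMSO, THF, −78 °C; Et3N, −78 to −40 °C; then Ph3P=CH2 (4 equiv, from Ph3PCH3Br and KN(SiMe3)2 in THF), −78 to 0 °C
Reagents that add atoms: methylenetriphenylphosphorane, C=P(c1ccccc1)(c1ccccc1)c1ccccc1
Why: One-pot Swern oxidation and Wittig methylenation (excess ylide also absorbs the ammonium salt) traps the epimerisable α-methyl aldehyde cold, so the stereocentre is carried over unchanged (now R by priority change).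

**Step 4**
Reactants: 6 methyl but-2-yn-1-yl[(2R)-2-methylbut-3-en-1-yl]carbamate
Product: 7 methyl (4R,4aR)-4,7-dimethyl-6-oxo-1,3,4,4a,5,6-hexahydro-2H-cyclopenta[c]pyridine-2-carboxylate
Conditions: Co2(CO)8 (1.1 equiv), CH2Cl2, rt, 2 h; then N-methylmorpholine N-oxide (8 equiv), 0 °C to rt
Reagents that add atoms: dicobalt octacarbonyl (supplies one CO), [Co].[Co].[C-]#[O+].[C-]#[O+].[C-]#[O+].[C-]#[O+].[C-]#[O+].[C-]#[O+].[C-]#[O+].[C-]#[O+]
Why: Intramolecular Pauson–Khand [2+2+1] cycloaddition closes both rings at once; the allylic methyl sits pseudo-equatorial in the chair-like cobaltacycle, so C4a–H forms anti to C4–H (4R,4aR), and the minor epimer is removed by chromatography.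

**Step 5**
Reactants: 7 methyl (4R,4aR)-4,7-dimethyl-6-oxo-1,3,4,4a,5,6-hexahydro-2H-cyclopenta[c]pyridine-2-carboxylate
Product: 9 methyl (4R,4aR,7R,7aS)-4,7-dimethyl-6-oxooctahydro-2H-cyclopenta[c]pyridine-2-carboxylate, via all-cis ketone 8 (not isolated)
Conditions: H2 (4 atm), 10% Pd/C, MeOH, rt; filter through Celite; then NaOMe (0.2 equiv) in the filtrate, rt, 12 h
Reagents that add atoms: none
Why: Heterogeneous syn-hydrogenation adds from the enone face opposite the C4 branch (the face of C4a–H) to give the cis-fused ketone, and base enolisation then epimerises C7 to the more stable isomer with the methyl trans to the C7a–C1 bond (thermodynamic control).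

**Step 6**
Reactants: 9 methyl (4R,4aR,7R,7aS)-4,7-dimethyl-6-oxooctahydro-2H-cyclopenta[c]pyridine-2-carboxylate
Product: 10 (4R,4aR,6R,7R,7aS)-2,4,7-trimethyloctahydro-1H-cyclopenta[c]pyridin-6-ol
Conditions: LiAlH4 (4 equiv), THF, −78 °C (1 h), then reflux (6 h); Fieser work-up
Reagents that add atoms: none
Why: Hydride reduction; the small hydride should attack from the convex face (the side of the ring-fusion hydrogens, the sense that gives trans alcohols from 2-methylcyclopentanones), setting 6R with the hydroxyl trans to the C7 methyl (minor 6S epimer separated), and at reflux the carbamate is reduced to N-methyl.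

**Step 7**
Reactants: 11 geraniol
Product: 12 (2E,6E)-2,6-dimethylocta-2,6-diene-1,8-diol
Conditions: SeO2 (0.3 equiv), t-BuOOH (70% aq., 3 equiv), salicylic acid (0.1 equiv), CH2Cl2, rt, 24–36 h
Reagents that add atoms: tert-butyl hydroperoxide (terminal oxygen source, relayed by catalytic SeO2), CC(C)(C)OO
Why: Sharpless allylic oxidation (ene reaction then [2,3]-sigmatropic shift) hydroxylates the E-methyl of the electron-richer distal alkene with E geometry kept; any over-oxidation to enal is harmless because both ends go to the acid next.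

**Step 8**
Reactants: 12 (2E,6E)-2,6-dimethylocta-2,6-diene-1,8-diol
Product: 14 (2E,6E)-2,6-dimethylocta-2,6-dienedioic acid, via dialdehyde 13 (not isolated)
Conditions: TEMPO (0.2 equiv), PhI(OAc)2 (2.5 equiv), CH2Cl2, rt; then t-BuOH/H2O, 2-methylbut-2-ene (20 equiv), NaClO2 (6 equiv), NaH2PO4 (6 equiv), 0 °C to rt
Reagents that add atoms: sodium chlorite, [Na+].[O-]Cl=O
Why: Nitroxyl-catalysed oxidation of both allylic alcohols to the bis-enal, then Pinnick oxidation in the same flask, gives the diacid without E/Z isomerisation.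

**Step 9**
Reactants: 10 (4R,4aR,6R,7R,7aS)-2,4,7-trimethyloctahydro-1H-cyclopenta[c]pyridin-6-ol; 15 Meldrum's acid; 16 vanillin
Product: 18 (4R,4aR,6R,7R,7aS)-2,4,7-trimethyloctahydro-1H-cyclopenta[c]pyridin-6-yl (2E)-3-(4-hydroxy-3-methoxyphenyl)prop-2-enoate, via malonic half-ester 17 (not isolated)
Conditions: 15 (1.2 equiv), toluene, 100 °C, 4 h; then 16 (1.3 equiv), pyridine, piperidine (0.2 equiv), 70 °C, 12 h
Reagents that add atoms: none
Why: Ring-opening acylation of Meldrum's acid by the alcohol (C6–O bond untouched, so retention) gives the malonic half-ester, whose decarboxylative Knoevenagel–Doebner condensation with vanillin gives the E-cinnamate with the phenol unprotected.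

**Step 10**
Reactants: 14 (2E,6E)-2,6-dimethylocta-2,6-dienedioic acid; 10 (4R,4aR,6R,7R,7aS)-2,4,7-trimethyloctahydro-1H-cyclopenta[c]pyridin-6-ol (2.3 equiv)
Product: 19 bis[(4R,4aR,6R,7R,7aS)-2,4,7-trimethyloctahydro-1H-cyclopenta[c]pyridin-6-yl] (2E,6E)-2,6-dimethylocta-2,6-dienedioate
Conditions: EDC·HCl (3 equiv), DMAP (1 equiv), CH2Cl2, 0 °C to rt, 24 h
Reagents that add atoms: none
Why: Steglich esterification acylates the alcohol oxygen, so C6 is retained and both E-alkenes stay conjugated.

**Step 11**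
Reactants: 18 (4R,4aR,6R,7R,7aS)-2,4,7-trimethyloctahydro-1H-cyclopenta[c]pyridin-6-yl (2E)-3-(4-hydroxy-3-methoxyphenyl)prop-2-enoate; 19 bis[(4R,4aR,6R,7R,7aS)-2,4,7-trimethyloctahydro-1H-cyclopenta[c]pyridin-6-yl] (2E,6E)-2,6-dimethylocta-2,6-dienedioate
Product: 20 bis[(4R,4aR,6R,7R,7aS)-2,4,7-trimethyloctahydro-1H-cyclopenta[c]pyridin-6-yl] (1R,2S,3S,4S)-4-(4-hydroxy-3-methoxyphenyl)-1-methyl-2-[(3E)-3-methyl-5-oxo-5-{[(4R,4aR,6R,7R,7aS)-2,4,7-trimethyloctahydro-1H-cyclopenta[c]pyridin-6-yl]oxy}pent-3-en-1-yl]cyclobutane-1,3-dicarboxylate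
Conditions: 19 (3 equiv, excess recovered), 18 added by syringe pump over 20 h, fac-Ir(dFppy)3 [Ir(C11H6F2N)3] (2 mol%), degassed MeCN (0.15 M in 19), 427 nm LEDs, 25 °C, 48 h; preparative HPLC
Reagents that add atoms: none
Why: Crossed [2+2] photocycloaddition by triplet energy transfer: only the ferulate is sensitised, its α-carbon adds to C3 of the α-methyl enoate (the β,β-disubstituted 6-ene is blocked) to give the benzylic/tertiary α-ester 1,4-diradical, which closes head-to-tail to the all-trans ring with the enoate E-relationship kept; the remote chiral esters bias the two faces only weakly, so the (1R,2S,3S,4S) isomer is separated from its cyclobutane-enantiomeric diastereomer.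

## Compound list

1 | (2R)-3-bromo-2-methylpropan-1-ol | OC[C@@H](C)CBr | starting material
2 | but-2-yn-1-amine hydrochloride | CC#CCN.Cl | starting material
3 | (2S)-3-(but-2-yn-1-ylamino)-2-methylpropan-1-ol | OC[C@@H](C)CNCC#CC | intermediate
4 | methyl but-2-yn-1-yl[(2S)-3-hydroxy-2-methylpropyl]carbamate | OC[C@@H](C)CN(CC#CC)C(=O)OC | intermediate
5 | methyl but-2-yn-1-yl[(2S)-2-methyl-3-oxopropyl]carbamate | O=C[C@@H](C)CN(CC#CC)C(=O)OC | intermediate
6 | methyl but-2-yn-1-yl[(2R)-2-methylbut-3-en-1-yl]carbamate | C=C[C@@H](C)CN(CC#CC)C(=O)OC | intermediate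
7 | methyl (4R,4aR)-4,7-dimethyl-6-oxo-1,3,4,4a,5,6-hexahydro-2H-cyclopenta[c]pyridine-2-carboxylate | O=C1C[C@H]2C(CN(C(=O)OC)C[C@@H]2C)=C1C | intermediate
8 | methyl (4R,4aR,7S,7aS)-4,7-dimethyl-6-oxooctahydro-2H-cyclopenta[c]pyridine-2-carboxylate | O=C1C[C@H]2[C@H](CN(C(=O)OC)C[C@@H]2C)[C@@H]1C | intermediate
9 | methyl (4R,4aR,7R,7aS)-4,7-dimethyl-6-oxooctahydro-2H-cyclopenta[c]pyridine-2-carboxylate | O=C1C[C@H]2[C@H](CN(C(=O)OC)C[C@@H]2C)[C@H]1C | intermediate
10 | (4R,4aR,6R,7R,7aS)-2,4,7-trimethyloctahydro-1H-cyclopenta[c]pyridin-6-ol | O[C@@H]1C[C@H]2[C@H](CN(C)C[C@@H]2C)[C@H]1C | intermediate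
11 | geraniol | CC(C)=CCC/C(C)=C/CO | starting material
12 | (2E,6E)-2,6-dimethylocta-2,6-diene-1,8-diol | OC/C(C)=C/CC/C(C)=C/CO | intermediate
13 | (2E,6E)-2,6-dimethylocta-2,6-dienedial | O=C/C(C)=C/CC/C(C)=C/C=O | intermediate
14 | (2E,6E)-2,6-dimethylocta-2,6-dienedioic acid | OC(=O)/C(C)=C/CC/C(C)=C/C(=O)O | intermediate
15 | Meldrum's acid (2,2-dimethyl-1,3-dioxane-4,6-dione) | CC1(C)OC(=O)CC(=O)O1 | starting material
16 | vanillin | COc1cc(C=O)ccc1O | starting material
17 | 3-oxo-3-{[(4R,4aR,6R,7R,7aS)-2,4,7-trimethyloctahydro-1H-cyclopenta[c]pyridin-6-yl]oxy}propanoic acid | OC(=O)CC(=O)O[C@@H]1C[C@H]2[C@H](CN(C)C[C@@H]2C)[C@H]1C | intermediate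
18 | (4R,4aR,6R,7R,7aS)-2,4,7-trimethyloctahydro-1H-cyclopenta[c]pyridin-6-yl (2E)-3-(4-hydroxy-3-methoxyphenyl)prop-2-enoate | COc1cc(/C=C/C(=O)O[C@@H]2C[C@H]3[C@H](CN(C)C[C@@H]3C)[C@H]2C)ccc1O | intermediate
19 | bis[(4R,4aR,6R,7R,7aS)-2,4,7-trimethyloctahydro-1H-cyclopenta[c]pyridin-6-yl] (2E,6E)-2,6-dimethylocta-2,6-dienedioate | O=C(O[C@@H]1C[C@H]2[C@H](CN(C)C[C@@H]2C)[C@H]1C)/C(C)=C/CC/C(C)=C/C(=O)O[C@@H]1C[C@H]2[C@H](CN(C)C[C@@H]2C)[C@H]1C | intermediate
20 | tris-ester target (name as in step 11) | COc1cc([C@@H]2[C@@H](C(=O)O[C@@H]3C[C@H]4[C@H](CN(C)C[C@@H]4C)[C@H]3C)[C@H](CC/C(C)=C/C(=O)O[C@@H]3C[C@H]4[C@H](CN(C)C[C@@H]4C)[C@H]3C)[C@@]2(C)C(=O)O[C@@H]2C[C@H]3[C@H](CN(C)C[C@@H]3C)[C@H]2C)ccc1O | target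

## Step count and risks

Total: 11 steps. Longest linear sequence: 8 steps (1 → 3 → 4 → 6 → 7 → 9 → 10 → 18 or 19 → 20).

**Most likely to fail: step 11.** Triplet ferulates mostly isomerise and homodimerise, a trisubstituted enoate is a slow radical acceptor, and the chiral esters will give little facial bias, so a low yield and a near 1:1 pair of all-trans diastereomers are expected. The fallback moves the photochemistry to cheap acids and sets out from 14 and 10. Commercial (E)-4-acetoxy-3-methoxycinnamic acid is irradiated with the same sensitiser in a tenfold excess of 14 to give the racemic all-trans triacid F1. This is converted to its tris(acid chloride) with oxalyl chloride and used to acylate 10 (3.6 equiv, pyridine, DMAP), giving the O-acetyl triester F2 together with its cyclobutane-enantiomeric diastereomer, which are separated by HPLC. Pyrrolidine in CH2Cl2 at 0 °C then cleaves only the aryl acetate, and the route is rejoined at 20.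

**Second: step 6.** The facial sense of hydride delivery rests on analogy, and if attack anti to the C7 methyl wins, the hydroxyl comes out cis to that methyl. The configuration at C6 should be checked by NOE before going on. The fallback sets out from 9: the same reduction then gives mainly the 6S alcohol F3, which is esterified with inversion under Mitsunobu conditions (PPh3, DIAD, THF) instead of with retention. With ferulic acid (the carboxylic acid reacts in preference to the phenol) it returns to the route at 18, and with 14 (0.45 equiv) at 19.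

**Third: step 3.** The α-methyl aldehyde 5 carries the only purchased stereocentre and can epimerise under the basic one-pot conditions, which would erode every later centre. The fallback avoids the aldehyde by reversing the polarity and sets out from 4. Mitsunobu reaction with 1-phenyl-1H-tetrazole-5-thiol gives the sulfide F4, and oxidation with 30% H2O2 and catalytic (NH4)6Mo7O24 gives the sulfone F5. Julia–Kocienski methylenation (KN(SiMe3)2, THF, −78 °C, then monomeric formaldehyde) forms the terminal alkene at a carbon next to, not on, the stereocentre and returns to the route at 6.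

## Further compounds

F1 | step 11 | rac-(1R,2S,3S,4S)-4-[4-(acetyloxy)-3-methoxyphenyl]-2-[(3E)-4-carboxy-3-methylbut-3-en-1-yl]-1-methylcyclobutane-1,3-dicarboxylic acid (enantiomer shown leads to 20) | COc1cc([C@@H]2[C@@H](C(=O)O)[C@H](CC/C(C)=C/C(=O)O)[C@@]2(C)C(=O)O)ccc1OC(C)=O
F2 | step 11 | O-acetyl derivative of 20 (aryl acetate in place of the phenol) | COc1cc([C@@H]2[C@@H](C(=O)O[C@@H]3C[C@H]4[C@H](CN(C)C[C@@H]4C)[C@H]3C)[C@H](CC/C(C)=C/C(=O)O[C@@H]3C[C@H]4[C@H](CN(C)C[C@@H]4C)[C@H]3C)[C@@]2(C)C(=O)O[C@@H]2C[C@H]3[C@H](CN(C)C[C@@H]3C)[C@H]2C)ccc1OC(C)=O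
F3 | step 6 | (4R,4aR,6S,7R,7aS)-2,4,7-trimethyloctahydro-1H-cyclopenta[c]pyridin-6-ol | O[C@H]1C[C@H]2[C@H](CN(C)C[C@@H]2C)[C@H]1C
F4 | step 3 | methyl but-2-yn-1-yl{(2S)-2-methyl-3-[(1-phenyl-1H-tetrazol-5-yl)sulfanyl]propyl}carbamate | COC(=O)N(CC#CC)C[C@H](C)CSC1=NN=NN1c1ccccc1
F5 | step 3 | methyl but-2-yn-1-yl{(2S)-2-methyl-3-[(1-phenyl-1H-tetrazol-5-yl)sulfonyl]propyl}carbamate | COC(=O)N(CC#CC)C[C@H](C)CS(=O)(=O)C1=NN=NN1c1ccccc1
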